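The aryl C2–O bond ortho to the tertiary carbinol is traced back to a C–H bond of a p-tolyl carbinol, whose benzene ring has two equivalent ortho positions (C2–H and C6–H) three bonds from the carbinol oxygen. The key step uses that oxygen as a tether: its diethylhydrosilyl ether is cyclised by iridium catalysis onto the ortho carbon, forming the aryl C–Si bond and a five-membered benzoxasilole ring in one operation; peroxide oxidation then turns C–Si into C–O. The precursor is 2-(p-tolyl)glycerol carrying isobutyrates on both primary oxygens and an O–SiHEt2 group on the tertiary oxygen, assembled from p-tolylmagnesium bromide and dihydroxyacetone acetonide.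

Key step: step 4

Remark: the target has no stereocentre, because the carbinol carbon bears two identical CH2O-isobutyryl arms, so nothing has to be controlled stereochemically. p-Tolylmagnesium bromide (THF solution) and chlorodiethylsilane are taken as purchased reagents.

Step 1
Reactants: 1 4-methylphenylmagnesium bromide; 2 2,2-dimethyl-1,3-dioxan-5-one
Product: 4 2-(4-methylphenyl)propane-1,2,3-triol, via p-tolyl dioxanol 3 (not isolated)
Conditions: THF, −78 → 0 °C; then 1 M aq HCl, rt
Reagents that add atoms: none
Why: Grignard 1,2-addition to the ketone gives the tertiary alkoxide, and the acidic quench protonates it and hydrolyses the isopropylidene acetal in the same flask (acetal hydrolysis), the two β-oxygens protecting the benzylic carbinol from ionisation; no stereocentre arises.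

Step 2
Reactants: 4 2-(4-methylphenyl)propane-1,2,3-triol; 5 2-methylpropanoyl chloride
Product: 6 2-hydroxy-2-(4-methylphenyl)propane-1,3-diyl bis(2-methylpropanoate)
Conditions: iPrCOCl (2.1 equiv), pyridine, CH2Cl2, −20 → 0 °C
Reagents that add atoms: 2-methylpropanoyl chloride (5), CC(C)C(=O)Cl
Why: Nucleophilic acyl substitution (esterification with an acid chloride) should acylate only the two equivalent primary hydroxyls, because the tertiary benzylic hydroxyl is too hindered to react without an acyl-transfer catalyst.

Step 3
Reactants: 6 2-hydroxy-2-(4-methylphenyl)propane-1,3-diyl bis(2-methylpropanoate); 7 chlorodiethylsilane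
Product: 8 2-[(diethylsilyl)oxy]-2-(4-methylphenyl)propane-1,3-diyl bis(2-methylpropanoate)
Conditions: Et2SiHCl (1.5 equiv), imidazole, DMAP (cat.), CH2Cl2, 0 °C → rt; hexane, filtration, used crude
Reagents that add atoms: chlorodiethylsilane (7), CC[SiH](Cl)CC
Why: O-Silylation of the tertiary alcohol by substitution at the Si–Cl bond of a small, reactive hydrochlorosilane should install the Si–H tether, and it keeps the esters away from the combination of free diethylsilane and an iridium catalyst, which could reduce ester carbonyls.

Step 4
Reactants: 8 2-[(diethylsilyl)oxy]-2-(4-methylphenyl)propane-1,3-diyl bis(2-methylpropanoate)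
Product: 9 (1,1-diethyl-6-methyl-1,3-dihydro-2,1-benzoxasilole-3,3-diyl)bis(methylene) bis(2-methylpropanoate)
Conditions: [Ir(cod)OMe]2 (2 mol %), 1,10-phenanthroline (5 mol %), norbornene (1.5 equiv), THF, 100 °C
Reagents that add atoms: none
Why: The Si–H bond of 8 adds oxidatively to phenanthroline-ligated monovalent iridium and the hydride is passed on to norbornene, leaving an iridium silyl that is held next to the arene by the Si–O–C tether and cleaves an ortho C–H bond; C–Si reductive elimination then releases 9 and returns the catalyst. This is the established iridium-catalysed hydroxyl-directed dehydrogenative ortho-silylation of benzylic hydrosilyl ethers, here applied to a tertiary carbinol. The one new ring, the five-membered 1,2-oxasilole (Si1–O2–C3–C3a–C7a), is closed by intramolecular Si–C(aryl) bond formation between Si1 and C7a. No stereocentre is created, since C3 carries two identical CH2O-isobutyryl arms. The step needs site selectivity for the ortho C–H bond and chemoselectivity over the ester carbonyls: the tether reaches the ortho carbon through a five-membered ring whereas the CH2 groups would demand a four-membered one, the para-methyl group makes C2–H and C6–H of the benzene ring equivalent so that only one regioisomer can form, and the hindered isobutyrates together with the absence of free dihydrosilane should disfavour carbonyl hydrosilylation.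

Step 5
Reactants: 9 (1,1-diethyl-6-methyl-1,3-dihydro-2,1-benzoxasilole-3,3-diyl)bis(methylene) bis(2-methylpropanoate)
Product: 10 2-hydroxy-2-(2-hydroxy-4-methylphenyl)propane-1,3-diyl bis(2-methylpropanoate)
Conditions: 30% aq H2O2, KHCO3, THF/MeOH, rt
Reagents that add atoms: hydrogen peroxide, OO
Why: Tamao–Fleming oxidation, in which hydroperoxide adds to the alkoxysilane silicon and the aryl group migrates from Si to O at the same ring carbon, should give the phenol and free the tertiary alcohol, while bicarbonate is too weak a base to cleave the branched isobutyrates at room temperature.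

Step 6
Reactants: 10 2-hydroxy-2-(2-hydroxy-4-methylphenyl)propane-1,3-diyl bis(2-methylpropanoate); 11 iodomethane
Product: 12 2-hydroxy-2-(2-methoxy-4-methylphenyl)propane-1,3-diyl bis(2-methylpropanoate)
Conditions: MeI, K2CO3, acetone, rt
Reagents that add atoms: iodomethane (11), CI
Why: Williamson ether synthesis, in which carbonate deprotonates only the phenol and the phenoxide is methylated by SN2, should leave the tertiary alcohol and both esters untouched.

Compound list
1 | 4-methylphenylmagnesium bromide (p-tolylmagnesium bromide) | Cc1ccc(cc1)[Mg]Br | starting material
2 | 2,2-dimethyl-1,3-dioxan-5-one | CC1(C)OCC(=O)CO1 | starting material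
3 | 2,2-dimethyl-5-(4-methylphenyl)-1,3-dioxan-5-ol (p-tolyl dioxanol, achiral) | Cc1ccc(cc1)C1(O)COC(C)(C)OC1 | intermediate (not isolated)
4 | 2-(4-methylphenyl)propane-1,2,3-triol (achiral) | Cc1ccc(cc1)C(O)(CO)CO | intermediate
5 | 2-methylpropanoyl chloride | CC(C)C(=O)Cl | starting material
6 | 2-hydroxy-2-(4-methylphenyl)propane-1,3-diyl bis(2-methylpropanoate) (achiral) | Cc1ccc(cc1)C(O)(COC(=O)C(C)C)COC(=O)C(C)C | intermediate
7 | chlorodiethylsilane | CC[SiH](Cl)CC | starting material
8 | 2-[(diethylsilyl)oxy]-2-(4-methylphenyl)propane-1,3-diyl bis(2-methylpropanoate) (achiral) | Cc1ccc(cc1)C(O[SiH](CC)CC)(COC(=O)C(C)C)COC(=O)C(C)C | intermediate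
9 | (1,1-diethyl-6-methyl-1,3-dihydro-2,1-benzoxasilole-3,3-diyl)bis(methylene) bis(2-methylpropanoate) (achiral) | Cc1ccc2c(c1)[Si](CC)(CC)OC2(COC(=O)C(C)C)COC(=O)C(C)C | intermediate
10 | 2-hydroxy-2-(2-hydroxy-4-methylphenyl)propane-1,3-diyl bis(2-methylpropanoate) (achiral) | Cc1ccc(c(O)c1)C(O)(COC(=O)C(C)C)COC(=O)C(C)C | intermediate
11 | iodomethane | CI | starting material
12 | 2-hydroxy-2-(2-methoxy-4-methylphenyl)propane-1,3-diyl bis(2-methylpropanoate) (achiral) | COc1cc(C)ccc1C(O)(COC(=O)C(C)C)COC(=O)C(C)C | target

Total step count: 6
Longest linear sequence: 6 steps (from 1 and 2 to 12)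

Steps most likely to fail

Step 4. The tethered Si–H may be diverted at iridium into reduction of an ester carbonyl, or cyclometalation at the crowded tertiary silyl ether may be so slow that the silyl ether redistributes or is lost. The fallback gives up the C–H functionalisation and brings the ring oxygen in with the aryl nucleophile. It sets out from 2 and comes back to the route at 12. Commercial 1-bromo-2-methoxy-4-methylbenzene is converted with Mg in THF into (2-methoxy-4-methylphenyl)magnesium bromide F1. This adds to 2 at −78 °C and, after an aqueous NH4Cl quench, should give 5-(2-methoxy-4-methylphenyl)-2,2-dimethyl-1,3-dioxan-5-ol F2. Aqueous acetic acid at mild temperature removes the acetal to give 2-(2-methoxy-4-methylphenyl)propane-1,2,3-triol F3. Acylation of its two primary hydroxyls with 5 and pyridine, as in step 2, leads to 12.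

Step 5. Perhydrolysis or methanolysis of the primary isobutyrates, or acyl transfer to the newly formed phenoxide, may accompany the basic peroxide oxidation. The fallback accepts complete loss of the esters and re-esterifies at the end. It sets out from 9 and comes back to the route at 12. Oxidation of 9 with H2O2 and KHCO3 is followed by K2CO3 in MeOH to complete deacylation, giving 2-(2-hydroxy-4-methylphenyl)propane-1,2,3-triol F4. MeI and K2CO3 in acetone methylate only the phenol, giving the methoxy triol F3 already met in the fallback for step 4. Selective acylation of the primary hydroxyls with 5 and pyridine then gives 12.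

Step 3. Silylation at the congested, inductively deactivated tertiary hydroxyl may stall, and the Si–H ether may hydrolyse during isolation. The fallback replaces chloride displacement by catalytic dehydrogenative Si–O coupling. It sets out from 6 and comes back to the route at 8. Alcohol 6 is treated with diethylsilane and [Ir(cod)OMe]2 (0.5 mol %) in THF at room temperature, and the excess silane is evaporated before the ligand and norbornene for step 4 are added to the same flask. This forms no salts and needs no isolation of 8, at the price of a short exposure of the esters to the free dihydrosilane.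

Further compounds
F1 | step 4 | (2-methoxy-4-methylphenyl)magnesium bromide | COc1cc(C)ccc1[Mg]Br
F2 | step 4 | 5-(2-methoxy-4-methylphenyl)-2,2-dimethyl-1,3-dioxan-5-ol | COc1cc(C)ccc1C1(O)COC(C)(C)OC1
F3 | step 4 | 2-(2-methoxy-4-methylphenyl)propane-1,2,3-triol | COc1cc(C)ccc1C(O)(CO)CO
F4 | step 5 | 2-(2-hydroxy-4-methylphenyl)propane-1,2,3-triol | Cc1ccc(c(O)c1)C(O)(CO)CO
F0 | step 3 | none | none
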